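**Strategy.** Ring D (C4, C6, C7, C16, C15; atoms counted along the SMILES of the target) is closed last through the C4–C15 bond. The precursor is a tricyclic cyclopentene (C15=C16, rings A–C, fused to the bromodecalin) whose C7 carries a 3-methyl-2-oxobutyl chain. Hydrogen-atom transfer from an iron hydride to C16 gives the tertiary C15 radical, which adds 5-exo to the isopropyl ketone. One operation creates the norbornane, the quaternary bridgehead C15 and the tertiary carbinol C4. It exploits the 1,3-cis relation of the C7 chain and C15 on ring C. Ring A comes from an enantiospecific bromonium cyclization, rings B and C from a Pauson–Khand reaction.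

Key step: step 13

Remarks on the chemistry (made before the steps):
- Numbering: atoms are counted along the SMILES of 19 as written in the compound list (C1–C3 isopropyl, C4, O5, C6 … C17, Br18, C19–C22, O23). Ring A = C10, C11, C17, C19, C20, C21; ring B = C9, C10, C11, C13, C14, C15; ring C = C15, C9, C8, C7, C16; ring D = C4, C6, C7, C16, C15.
- Assumption: the palladium-mediated allylic substitution of step 12 is taken to run by outer-sphere attack, i.e. with net retention at C7.
- Compounds 1, 4 and 15 are taken as commercial.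

Step 1
Reactants: 1 hexa-1,5-diyne
Product: 3 (E)-1-iodo-2-methylhex-1-en-5-yne, via alkenylalane 2 (not isolated)
Conditions: Me3Al, Cp2ZrCl2 (20 mol %), H2O (substoichiometric), CH2Cl2, −20 °C, threefold excess of 1; then I2, THF, −30 to 0 °C
Reagents that add atoms: trimethylaluminium, C[Al](C)C; iodine, II
Why: Negishi zirconium-catalysed carboalumination adds methyl and aluminium syn across one terminal alkyne with methyl on the internal carbon, and iodine cleaves the C–Al bond with retention, so the (E)-trisubstituted alkenyl iodide should result; the excess of the symmetrical diyne limits double addition.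

Step 2
Reactants: 3 (E)-1-iodo-2-methylhex-1-en-5-yne; 4 (3-ethoxy-3-oxopropyl)zinc bromide
Product: 5 ethyl (E)-5-methylnon-4-en-8-ynoate
Conditions: Pd(PPh3)4 (5 mol %), THF, 50 °C
Reagents that add atoms: none
Why: Negishi sp2–sp3 cross-coupling of the alkenyl iodide with the ester-bearing alkylzinc reagent should proceed with retention of the alkene geometry and tolerate the ester and the terminal alkyne.

Step 3
Reactants: 5 ethyl (E)-5-methylnon-4-en-8-ynoate
Product: 6 ethyl 3-[(2R,3R)-3-(but-3-yn-1-yl)-3-methyloxiran-2-yl]propanoate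
Conditions: D-fructose-derived ketone catalyst of the Shi epoxidation (30 mol %), Oxone, K2CO3, Bu4NHSO4, MeCN/dimethoxymethane–aqueous buffer (pH 10.5), 0 °C
Reagents that add atoms: potassium peroxymonosulfate, [K+].[O-]S(=O)(=O)OO
Why: Shi asymmetric epoxidation: the chiral dioxirane transfers oxygen to the electron-rich (E)-trisubstituted alkene through the spiro transition state, which should give the (2R,3R)-epoxide, while the alkyne and the ester are not oxidised.

Step 4
Reactants: 6 ethyl 3-[(2R,3R)-3-(but-3-yn-1-yl)-3-methyloxiran-2-yl]propanoate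
Product: 8 1-[(2R,3R)-3-(but-3-yn-1-yl)-3-methyloxiran-2-yl]hex-5-en-3-one, via Weinreb amide 7 (not isolated)
Conditions: MeNH(OMe)·HCl, i-PrMgCl, THF, −20 °C; then allylMgBr, −78 to 0 °C; aq. NH4Cl
Reagents that add atoms: allylmagnesium bromide, C=CC[Mg]Br
Why: Weinreb ketone synthesis in one flask: the chelated tetrahedral adduct of the amide with the allyl Grignard reagent collapses only on work-up, so the allyl ketone should form without over-addition and without opening of the hindered trisubstituted epoxide.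

Step 5
Reactants: 8 1-[(2R,3R)-3-(but-3-yn-1-yl)-3-methyloxiran-2-yl]hex-5-en-3-one
Product: 9 (7S,8R)-7-bromo-8-hydroxy-8-methyldodec-1-en-11-yn-4-one
Conditions: Li2NiBr4, THF, 0 °C to rt; aqueous phosphate buffer (pH 7)
Reagents that add atoms: dilithium tetrabromonickelate, [Li+].[Li+].[Ni+2].[Br-].[Br-].[Br-].[Br-]
Why: Under non-acidic conditions bromide opens the epoxide by SN2 attack at the less substituted carbon C17 with inversion, which keeps the tertiary C–O bond and fixes the (S)-configured C–Br centre.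

Step 6
Reactants: 9 (7S,8R)-7-bromo-8-hydroxy-8-methyldodec-1-en-11-yn-4-one
Product: 10 (3Z,7S,8R)-7-bromo-8-methyl-4,8-bis(trimethylsilyloxy)dodeca-1,3-dien-11-yne
Conditions: TMSOTf (2.4 equiv), Et3N, CH2Cl2, −78 to 0 °C
Reagents that add atoms: trimethylsilyl trifluoromethanesulfonate, C[Si](C)(C)OS(=O)(=O)C(F)(F)F
Why: Soft enolisation silylates the tertiary hydroxyl and converts the ketone into the conjugated silyl dienol ether by deprotonation of the doubly activated C10 methylene between the carbonyl and the vinyl group.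

Step 7
Reactants: 10 (3Z,7S,8R)-7-bromo-8-methyl-4,8-bis(trimethylsilyloxy)dodeca-1,3-dien-11-yne
Product: 11 (2S,3S,4S)-4-bromo-3-(but-3-yn-1-yl)-2-ethenyl-3-methylcyclohexan-1-one
Conditions: SnCl4 (1.2 equiv), 2,6-di-tert-butylpyridine, CH2Cl2, −78 °C
Reagents that add atoms: none
Why: The Lewis acid ionises the tertiary silyl ether with neighbouring-group participation of bromine to a configurationally defined bromonium ion, which C10 of the silyl dienol ether opens at C11 with inversion in a chair-like transition state (cation–olefin cyclisation ended by a silyl enol ether, a Mukaiyama-type SN1 alkylation), so that C17 keeps its configuration, C11 follows from the anti opening and the vinyl group at C10 should take the equatorial position.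

Step 8
Reactants: 11 (2S,3S,4S)-4-bromo-3-(but-3-yn-1-yl)-2-ethenyl-3-methylcyclohexan-1-one
Product: 12 (1R,2S,3S,4S)-4-bromo-3-(but-3-yn-1-yl)-2-ethenyl-1,3-dimethylcyclohexan-1-ol
Conditions: MeLi, CeCl3 (dried), THF, −78 °C
Reagents that add atoms: methyllithium, [Li]C
Why: The weakly basic organocerium reagent should add to the enolisable α-vinyl ketone without deprotonation, from the equatorial direction because the axial C12 methyl group blocks the axial path (1,3-diaxial), which sets the axial tertiary alcohol at C21.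

Step 9
Reactants: 12 (1R,2S,3S,4S)-4-bromo-3-(but-3-yn-1-yl)-2-ethenyl-1,3-dimethylcyclohexan-1-ol
Product: 13 (5aS,6S,9R,9aS,9bS)-6-bromo-9-hydroxy-5a,9-dimethyl-1,4,5,5a,6,7,8,9,9a,9b-decahydro-2H-cyclopenta[a]naphthalen-2-one
Conditions: Co2(CO)8 (10 mol %), tetramethylthiourea (60 mol %), CO (1 atm), toluene, 70 °C
Reagents that add atoms: carbon monoxide, [C-]#[O+]
Why: The intramolecular Pauson–Khand [2+2+1] cycloaddition of the 1,7-enyne closes rings B and C at once; the trans-diequatorial vinyl and butynyl groups give the trans-fused ring B, and C9–H should become axial because C8 must lie pseudo-equatorial next to the sp2 carbon C15.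

Step 10
Reactants: 13 (5aS,6S,9R,9aS,9bS)-6-bromo-9-hydroxy-5a,9-dimethyl-1,4,5,5a,6,7,8,9,9a,9b-decahydro-2H-cyclopenta[a]naphthalen-2-one
Product: 14 (2R,5aS,6S,9R,9aS,9bS)-6-bromo-5a,9-dimethyl-2,4,5,5a,6,7,8,9,9a,9b-decahydro-1H-cyclopenta[a]naphthalene-2,9-diol
Conditions: (S)-2-methyl-CBS-oxazaborolidine (20 mol %), catecholborane, toluene, −78 °C
Reagents that add atoms: none
Why: The Corey–Bakshi–Shibata reduction is 1,2-selective for the enone and catalyst-controlled, the (S)-oxazaborolidine delivering hydride to the face that gives the (2R)-allylic alcohol with the hydroxyl cis to C9–H.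

Step 11
Reactants: 14 (2R,5aS,6S,9R,9aS,9bS)-6-bromo-5a,9-dimethyl-2,4,5,5a,6,7,8,9,9a,9b-decahydro-1H-cyclopenta[a]naphthalene-2,9-diol; 15 methyl 4-methyl-3-oxopentanoate
Product: 16 (2R,5aS,6S,9R,9aS,9bS)-6-bromo-9-hydroxy-5a,9-dimethyl-2,4,5,5a,6,7,8,9,9a,9b-decahydro-1H-cyclopenta[a]naphthalen-2-yl 4-methyl-3-oxopentanoate
Conditions: DMAP (cat.), toluene, reflux with removal of MeOH
Reagents that add atoms: none
Why: Transesterification of the β-keto ester (through its acylketene) should acylate the secondary allylic hydroxyl and leave the hindered tertiary hydroxyl at C21 untouched.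

Step 12
Reactants: 16 (2R,5aS,6S,9R,9aS,9bS)-6-bromo-9-hydroxy-5a,9-dimethyl-2,4,5,5a,6,7,8,9,9a,9b-decahydro-1H-cyclopenta[a]naphthalen-2-yl 4-methyl-3-oxopentanoate
Product: 18 1-[(2S,5aS,6S,9R,9aS,9bS)-6-bromo-9-hydroxy-5a,9-dimethyl-2,4,5,5a,6,7,8,9,9a,9b-decahydro-1H-cyclopenta[a]naphthalen-2-yl]-3-methylbutan-2-one, via beta-keto acid 17 (not isolated)
Conditions: Pd(PPh3)4 (5 mol %), THF, rt
Reagents that add atoms: none
Why: Palladium-catalysed decarboxylative allylic alkylation (Carroll-type Tsuji reaction): zerovalent palladium ionises the allylic ester anti to the leaving group, the β-keto carboxylate attacks the less hindered terminus C7 anti to palladium (C15 is fully substituted), and loss of CO2 should give the ketone with net retention at C7 and the alkene kept at C15=C16.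

Step 13
Reactants: 18 1-[(2S,5aS,6S,9R,9aS,9bS)-6-bromo-9-hydroxy-5a,9-dimethyl-2,4,5,5a,6,7,8,9,9a,9b-decahydro-1H-cyclopenta[a]naphthalen-2-yl]-3-methylbutan-2-one
Product: 19 (2R,3aR,5aS,6S,9R,9aS,9bS,10R)-6-bromo-5a,9-dimethyl-10-(propan-2-yl)perhydro-2,3a-ethanocyclopenta[a]naphthalene-9,10-diol (CNP0362628.1)
Conditions: Fe(acac)3 (0.5 equiv), PhSiH3 (2.5 equiv), EtOH/ethylene glycol, 60 °C, argon
Reagents that add atoms: none
Why: An iron hydride formed from Fe(acac)3 and PhSiH3 transfers a hydrogen atom to the less substituted C16 of the trisubstituted alkene, the tertiary C15 radical adds to the carbonyl carbon C4, and the alkoxyl radical is reduced and protonated; the closest known reaction type is the hydrogen-atom-transfer-initiated radical cyclisation of alkene-tethered ketones to tertiary alcohols. Ring D closes in the 5-exo-trig mode onto the C=O group and completes the bicyclo[2.2.1]heptane. C15 is controlled by the tether, because the ketone chain on C7 reaches only the face of ring C that is cis to C7–C6 and anti to C10 at C9. C4 is controlled in the reversible addition: the isopropyl group should take the endo position, away from the C14 methylene and the syn hydrogen of C16 that flank the exo position, and the alkoxyl radical with exo oxygen should also be the one reduced faster from the open exo side. The step needs chemoselective hydrogen-atom transfer beside the secondary bromide, the ketone and the hydroxyl group (only one alkene is present) and exo-oxygen selectivity at C4, which is the main uncertainty.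

**Compound list**

1 | hexa-1,5-diyne | C#CCCC#C | starting material
2 | dimethyl[(1E)-2-methylhex-1-en-5-yn-1-yl]alumane | C[Al](C)/C=C(C)/CCC#C | intermediate (not isolated)
3 | (E)-1-iodo-2-methylhex-1-en-5-yne | I/C=C(C)/CCC#C | intermediate
4 | (3-ethoxy-3-oxopropyl)zinc bromide | CCOC(=O)CC[Zn]Br | starting material
5 | ethyl (E)-5-methylnon-4-en-8-ynoate | CCOC(=O)CC/C=C(C)/CCC#C | intermediate
6 | ethyl 3-[(2R,3R)-3-(but-3-yn-1-yl)-3-methyloxiran-2-yl]propanoate | CCOC(=O)CC[C@H]1O[C@]1(C)CCC#C | intermediate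
7 | 3-[(2R,3R)-3-(but-3-yn-1-yl)-3-methyloxiran-2-yl]-N-methoxy-N-methylpropanamide | CON(C)C(=O)CC[C@H]1O[C@]1(C)CCC#C | intermediate (not isolated)
8 | 1-[(2R,3R)-3-(but-3-yn-1-yl)-3-methyloxiran-2-yl]hex-5-en-3-one | C=CCC(=O)CC[C@H]1O[C@]1(C)CCC#C | intermediate
9 | (7S,8R)-7-bromo-8-hydroxy-8-methyldodec-1-en-11-yn-4-one | C=CCC(=O)CC[C@H](Br)[C@](C)(O)CCC#C | intermediate
10 | (3Z,7S,8R)-7-bromo-8-methyl-4,8-bis(trimethylsilyloxy)dodeca-1,3-dien-11-yne | C=C/C=C(\O[Si](C)(C)C)CC[C@H](Br)[C@](C)(O[Si](C)(C)C)CCC#C | intermediate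
11 | (2S,3S,4S)-4-bromo-3-(but-3-yn-1-yl)-2-ethenyl-3-methylcyclohexan-1-one | C=C[C@H]1[C@](C)(CCC#C)[C@@H](Br)CCC1=O | intermediate
12 | (1R,2S,3S,4S)-4-bromo-3-(but-3-yn-1-yl)-2-ethenyl-1,3-dimethylcyclohexan-1-ol | C=C[C@H]1[C@](C)(CCC#C)[C@@H](Br)CC[C@@]1(C)O | intermediate
13 | (5aS,6S,9R,9aS,9bS)-6-bromo-9-hydroxy-5a,9-dimethyl-1,4,5,5a,6,7,8,9,9a,9b-decahydro-2H-cyclopenta[a]naphthalen-2-one | O=C1C[C@H]2[C@H]3[C@](C)(CCC2=C1)[C@@H](Br)CC[C@@]3(C)O | intermediate
14 | (2R,5aS,6S,9R,9aS,9bS)-6-bromo-5a,9-dimethyl-2,4,5,5a,6,7,8,9,9a,9b-decahydro-1H-cyclopenta[a]naphthalene-2,9-diol | O[C@@H]1C[C@H]2[C@H]3[C@](C)(CCC2=C1)[C@@H](Br)CC[C@@]3(C)O | intermediate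
15 | methyl 4-methyl-3-oxopentanoate | COC(=O)CC(=O)C(C)C | starting material
16 | (2R,5aS,6S,9R,9aS,9bS)-6-bromo-9-hydroxy-5a,9-dimethyl-2,4,5,5a,6,7,8,9,9a,9b-decahydro-1H-cyclopenta[a]naphthalen-2-yl 4-methyl-3-oxopentanoate | CC(C)C(=O)CC(=O)O[C@@H]1C[C@H]2[C@H]3[C@](C)(CCC2=C1)[C@@H](Br)CC[C@@]3(C)O | intermediate
17 | 2-[(2R,5aS,6S,9R,9aS,9bS)-6-bromo-9-hydroxy-5a,9-dimethyl-2,4,5,5a,6,7,8,9,9a,9b-decahydro-1H-cyclopenta[a]naphthalen-2-yl]-4-methyl-3-oxopentanoic acid (either configuration at C2 of the acid) | CC(C)C(=O)C(C(=O)O)[C@@H]1C[C@H]2[C@H]3[C@](C)(CCC2=C1)[C@@H](Br)CC[C@@]3(C)O | intermediate (not isolated)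
18 | 1-[(2S,5aS,6S,9R,9aS,9bS)-6-bromo-9-hydroxy-5a,9-dimethyl-2,4,5,5a,6,7,8,9,9a,9b-decahydro-1H-cyclopenta[a]naphthalen-2-yl]-3-methylbutan-2-one | CC(C)C(=O)C[C@@H]1C[C@H]2[C@H]3[C@](C)(CCC2=C1)[C@@H](Br)CC[C@@]3(C)O | intermediate
19 | (2R,3aR,5aS,6S,9R,9aS,9bS,10R)-6-bromo-5a,9-dimethyl-10-(propan-2-yl)perhydro-2,3a-ethanocyclopenta[a]naphthalene-9,10-diol (CNP0362628.1) | CC(C)[C@]1(O)C[C@@H]2C[C@H]3[C@H]4[C@](C)(CC[C@@]31C2)[C@@H](Br)CC[C@@]4(C)O | target

**Step count and risks**

Total step count: 13. Longest linear sequence: 13 steps (from 1).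

Steps most likely to fail:

1. Step 13. The addition of the C15 radical to the ketone is reversible and builds a strained bicycle, so the radical may be reduced before ring closure, and the facial selectivity at C4 may be poor. The fallback sets out from 14 and comes back at 19. Compound 14 is esterified with cyanoacetic acid (DCC, DMAP) to the cyanoacetate F1. Pd(PPh3)4 in THF then effects decarboxylative allylation with net retention to the nitrile F2. Fe(acac)3/PhSiH3 in EtOH closes ring D by hydrogen-atom-transfer radical cyclisation onto the nitrile, and hydrolysis of the imine gives the ring D ketone F3. KHMDS/PhNTf2 converts it into the enol triflate F4, and Negishi coupling with isopropylzinc bromide (Pd(OAc)2, CPhos) gives the 2-isopropylnorbornene F5. Mukaiyama hydration (Co(acac)2, PhSiH3, O2; then PPh3) adds hydrogen to C6 and traps the tertiary C4 radical from the exo face, which returns to 19.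

2. Step 7. After ionisation the bromonium ion may lose a proton or be captured by oxygen, and the silyl dienol ether may be cleaved by the Lewis acid before the C–C bond forms. The fallback sets out from 6 and comes back at 11. Claisen condensation of 6 with the lithium enolate of tert-butyl acetate gives the β-keto ester F6, and Li2NiBr4 opens the epoxide to the bromohydrin F7. SnCl4 in CH2Cl2 cyclises it through the enol of the β-keto ester, a stabilised carbon nucleophile for cation–olefin cyclisations, to the bromo β-keto ester F8. Vinylation of its potassium enolate with ethenyl(phenyl)iodonium tetrafluoroborate gives the α-vinyl β-keto ester F9. CF3CO2H then cleaves the tert-butyl ester, and decarboxylation with equilibration at C10 returns to 11.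

3. Step 12. Double allylation of the β-keto carboxylate or β-hydride elimination of the allylpalladium intermediate to a diene may compete with the wanted substitution. The fallback sets out from 14 and comes back at 18. Methyl chloroformate and pyridine convert 14 into the methyl carbonate F10. Tsuji–Trost alkylation with 15 (Pd(PPh3)4, THF) gives, with net retention, the alkylated β-keto ester F11. Krapcho dealkoxycarbonylation (LiCl, wet DMSO, 130 °C) returns to 18.

**Further compounds**

F1 | step 13 | (2R,5aS,6S,9R,9aS,9bS)-6-bromo-9-hydroxy-5a,9-dimethyl-2,4,5,5a,6,7,8,9,9a,9b-decahydro-1H-cyclopenta[a]naphthalen-2-yl cyanoacetate | N#CCC(=O)O[C@@H]1C[C@H]2[C@H]3[C@](C)(CCC2=C1)[C@@H](Br)CC[C@@]3(C)O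
F2 | step 13 | 2-[(2S,5aS,6S,9R,9aS,9bS)-6-bromo-9-hydroxy-5a,9-dimethyl-2,4,5,5a,6,7,8,9,9a,9b-decahydro-1H-cyclopenta[a]naphthalen-2-yl]acetonitrile | N#CC[C@@H]1C[C@H]2[C@H]3[C@](C)(CCC2=C1)[C@@H](Br)CC[C@@]3(C)O
F3 | step 13 | (2R,3aR,5aS,6S,9R,9aS,9bS)-6-bromo-9-hydroxy-5a,9-dimethylperhydro-2,3a-ethanocyclopenta[a]naphthalen-10-one (ring D ketone at C4) | O=C1C[C@@H]2C[C@H]3[C@H]4[C@](C)(CC[C@@]31C2)[C@@H](Br)CC[C@@]4(C)O
F4 | step 13 | enol triflate of F3 (C4=C6 double bond, triflyloxy on C4, other stereocentres as in 19) | O=S(=O)(OC1=C[C@@H]2C[C@H]3[C@H]4[C@](C)(CC[C@@]31C2)[C@@H](Br)CC[C@@]4(C)O)C(F)(F)F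
F5 | step 13 | 2-isopropylnorbornene analogue of 19 (C4=C6 double bond, isopropyl on C4, other stereocentres as in 19) | CC(C)C1=C[C@@H]2C[C@H]3[C@H]4[C@](C)(CC[C@@]31C2)[C@@H](Br)CC[C@@]4(C)O
F6 | step 7 | tert-butyl 5-[(2R,3R)-3-(but-3-yn-1-yl)-3-methyloxiran-2-yl]-3-oxopentanoate | CC(C)(C)OC(=O)CC(=O)CC[C@H]1O[C@]1(C)CCC#C
F7 | step 7 | tert-butyl (6S,7R)-6-bromo-7-hydroxy-7-methyl-3-oxoundec-10-ynoate | CC(C)(C)OC(=O)CC(=O)CC[C@H](Br)[C@](C)(O)CCC#C
F8 | step 7 | tert-butyl (2S,3S)-3-bromo-2-(but-3-yn-1-yl)-2-methyl-6-oxocyclohexane-1-carboxylate (C1 not defined) | CC(C)(C)OC(=O)C1C(=O)CC[C@H](Br)[C@@]1(C)CCC#C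
F9 | step 7 | tert-butyl (2S,3S)-3-bromo-2-(but-3-yn-1-yl)-1-ethenyl-2-methyl-6-oxocyclohexane-1-carboxylate (C1 not defined) | CC(C)(C)OC(=O)C1(C=C)C(=O)CC[C@H](Br)[C@@]1(C)CCC#C
F10 | step 12 | (2R,5aS,6S,9R,9aS,9bS)-6-bromo-9-hydroxy-5a,9-dimethyl-2,4,5,5a,6,7,8,9,9a,9b-decahydro-1H-cyclopenta[a]naphthalen-2-yl methyl carbonate | COC(=O)O[C@@H]1C[C@H]2[C@H]3[C@](C)(CCC2=C1)[C@@H](Br)CC[C@@]3(C)O
F11 | step 12 | methyl 2-[(2R,5aS,6S,9R,9aS,9bS)-6-bromo-9-hydroxy-5a,9-dimethyl-2,4,5,5a,6,7,8,9,9a,9b-decahydro-1H-cyclopenta[a]naphthalen-2-yl]-4-methyl-3-oxopentanoate (either configuration at C2 of the ester) | CC(C)C(=O)C(C(=O)OC)[C@@H]1C[C@H]2[C@H]3[C@](C)(CCC2=C1)[C@@H](Br)CC[C@@]3(C)O
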